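**Compound numbers used throughout**

1 chloro acetal, 2 butynediol, 3 Grignard reagent from 1, 4 alkenylmagnesium adduct, 5 acetal butenolide, 6 hydroxy aldehyde, 7 silyl ether aldehyde, 8 enal, 9 butynol, 10 alkenylmagnesium from 9, 11 iodo alcohol, 12 iodoenone, 13 boron enolate, 14 boron aldolate, 15 aldol, 16 anti diol, 17 diacetate, 18 silyloxyfuran, 19 silyl formyl ester, 20 hydroxybutenolide, 21 methyl formyl ester (cyclisation precursor), 22 alkenylchromium, 23 chromium alkoxide, 24 C13 silyl ether of the target, 25 target.

## Analysis of the target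

Compound 25 is a germacrane-type lactone: a ten-membered carbocycle (C1–C10) fused through the C6–C7 bond to a butenolide (ring oxygen on C6, C7=C11, C12 carbonyl) whose α-carbon C11 carries a free hydroxymethyl group (C13). The carbocycle holds a Z trisubstituted alkene C4=C5 (methyl C15 on C4), an exocyclic methylene C10=C14, and acetoxy groups on C1 and C3. There are three stereocentres: C1 (S) and C3 (S) form a 1,3-anti diacetate across C2, and C6 (R) lies on the far side of the alkene, out of reach of simple 1,2- or 1,3-induction from them. Both acetates are allylic and therefore open to ionisation and to cleavage by nucleophiles. The C6 hydrogen is γ to the lactone carbonyl and allylic twice over, so it can epimerise. The primary C13 hydroxyl has to stay distinguishable from the two secondary ones that end up acetylated. The hard parts are the closure of a strained ten-membered ring around a Z trisubstituted alkene and the control of the isolated C6 centre. The strategy rests on one feature: C6 is at once the allylic carbinol carbon of C4=C5 and the γ-carbon of the butenolide, and C12 is held cis to it across the tetrasubstituted C7=C11 bond, so that a single C–C bond formation at C6 leaves an alkoxide placed to close the lactone.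

## Retrosynthetic reasoning

25 to 24. The free C13 hydroxyl is traced to the silyl ether 24. It is released last because fluoride removes a primary silyl ether without touching two allylic acetates, whereas an ester-type group on C13 could not be told apart from them.

24 to 21. The C5–C6 bond and the O–C12 bond are cut together. This opens both rings and leads to the open chain 21, with a (Z)-alkenyl iodide at C5 and a C6 formyl group cis to the C12 methyl ester. A cut at C1–C2 or C2–C3 would leave C6 and the butenolide to be built separately and would ask an aldol reaction to close a medium ring. A metathesis cut at C4=C5 would leave the geometry of a trisubstituted ring alkene to chance. The chosen cut gains two rings, two skeletal bonds and the last stereocentre in one operation, with the product one step from 25. The forward reaction has to add an alkenyl metal to an aldehyde in the presence of two acetates and a conjugated ester, keep the Z geometry, pick one face at C6, and cyclise in preference to intermolecular coupling.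

21 to 20 to 18 to 17. The cis formyl ester 21 is the ring-opened, O-methylated form of the γ-hydroxybutenolide 20, which is the γ-oxidation product of the butenolide 17 by way of its 2-silyloxyfuran 18. The C6 aldehyde is kept latent as the lactone CH2 because a free aldehyde could not be carried through the aldol and reduction steps that build C1–C3. The lactone also locks the cis geometry at C7=C11 that the key step needs. The forward steps need γ-selective oxidation that outruns oxidation of the other alkenes, and esterification of the open form, not the cyclic one.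

17 to 16 to 15. The acetates come from the anti diol 16. The C3 carbinol is traced to the C3 ketone of 15, so that a hydroxyl-directed reduction from C1 sets C3 in the anti sense.

15 to 8 and 12. The C1–C2 bond is cut as an aldol bond. This divides the chain into two pieces of similar size, creates C1 under reagent control and brings in the Z iodoalkene intact. The forward reaction must enolise 12 at its only α-methyl group and add to the si face of the formyl group of 8.

12 to 11 to 9. The Z iodoalkene is traced to an anti-carbomagnesiation–iodination of the propargylic alcohol 9, followed by oxidation of the carbinol. Chelation fixes the geometry, and the carbinol stereocentre of 9 is lost, so racemic material serves.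

8 to 7 to 6. C14 is cut off as a one-carbon unit, added by α-methylenation of the aldehyde 7. A four-carbon piece that already carried the methylene would need two primary hydroxyls of near-equal reactivity to be told apart. Here the aldehyde itself directs where C14 goes. The silyl ether 7 comes from the alcohol 6.

6 to 1 and 2. The C7–C8 and C11–C12 bonds are cut. Anti-carbomagnesiation of the symmetric diol 2 by the Grignard reagent 3 (from 1) gives 4. Carboxylation and acid then close the butenolide 5 and free the aldehyde 6. The tetrasubstituted alkene is formed with defined geometry in one flask, and the symmetry of 2 removes any regiochemical question.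

## Alternatives that were turned down

Alternative 1: Here the macrocycle would come from the cis-fused hydroazulenol mesylate A1, in which an extra C4–C10 bond splits the future ring into a five- and a seven-membered ring. In the forward step a hindered potassium alkoxide base forms the C10 alkoxide, the C4–C10 bond breaks as the C5 sulfonate leaves, and this Grob fragmentation would give the cyclodecenone A2 with the C10 ketone, the Z alkene and C7 masked as a ketal.
- For: the ring opens by a unimolecular, stereospecific process that needs no dilution. The alkene geometry follows from the relative configuration at C4 and C5. On reliability of medium-ring formation this route is stronger than a ring closure.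
- Against: A1 needs a quaternary C4, a tertiary C10 carbinol and a C5 sulfonate, three stereocentres that serve only as scaffolding and are destroyed. A2 still lacks C14, which would require olefination of a hindered ketone next to the epimerisable C1 centre. A2 also lacks all three butenolide carbons C11–C13, and it carries silyl and benzyl-type ethers that would have to be exchanged for two acetates.
- Comparison: many steps would follow the key step, against one in the chosen route. The chosen route secures the Z geometry in acyclic form by chelation-controlled carbomagnesiation, builds no sacrificial stereocentres, and closes both rings at once.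

Alternative 2: Here the carbocycle is traced to the ten-membered lactone A3, whose ring oxygen and C14 stand where C8 and C9 will be. Methylenation of the lactone carbonyl with a titanium methylidene reagent would give the cyclic allyl vinyl ether A4. Heating would then trigger a Claisen rearrangement that forms C8–C9, breaks O–C14 and gives the carbocyclic ketone A5 with the C7 carbonyl and the C10=C14 methylene.
- For: the C–C bond forms in a concerted unimolecular step between two unfunctionalised carbons, and the exocyclic methylene appears in the same step. On these two points it is as strong as or stronger than an organometallic ring closure.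
- Against: the hard ring closure is only moved to the lactonisation that makes A3, a ten-membered lactone containing a Z alkene. The rearrangement must pass through a bridged transition state in which C7 and C10 are tied by the six-atom chain C6–C1. The C6 centre of A5 is α to the new ketone and allylic, and so liable to epimerise under the thermal conditions. The whole butenolide and the acetate pattern remain to be installed afterwards.
- Comparison: the chosen route adds the methylene early by a simple aldehyde methylenation, needs no medium-ring lactonisation, and finishes the skeleton in the key step.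

Alternative 3: Here the ring would be closed between C1 and C2. The aldoxime A6 would be oxidised with hypochlorite to the nitrile oxide A7, which would add across the terminal C2=C3 alkene of the (Z)-diene to give the isoxazoline-bridged macrocycle A8, forming C1–C2 and O–C3.
- For: A8 already holds the butenolide, C6 and the C13 silyl ether, the C1/C3 oxygen pattern arrives in masked form, and no stoichiometric metal is needed. In late-stage convergence it is as strong as the chosen route.
- Against: A6 presupposes that C6 and the butenolide have been made by some other C5–C6 construction, which is as demanding as the chosen key step. A7 is a conjugated nitrile oxide and prone to dimerisation while a strained bridged ring forms slowly. C3 would be set during the macrocyclisation under remote control from C6 only. After A8 there remain N–O cleavage in the presence of reducible alkenes, an anti reduction of an α-methylene ketone, acetylation and desilylation.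
- Comparison: the chosen route sets C1 and C3 in the open chain by reagent and 1,3-control before the ring exists and keeps the post-cyclisation sequence to one step.

Key step: step 12

Remarks on the chemistry:
- Atom labels C1–C15 are those defined in the analysis.
- 9 is used as the racemate, because its carbinol carbon becomes the C3 carbonyl carbon of 12.
- 1 is taken to be a commercial chloro acetal.
- The sense of induction of the boron reagent in step 6 is assigned by analogy and would be confirmed on the first run; that of the ligand in step 12 would be established in a first screen.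

## Route

Step 1
Reactants: 1 2-(3-chloropropyl)-1,3-dioxolane; 2 but-2-yne-1,4-diol
Product: 6 4-[4-(hydroxymethyl)-5-oxo-2,5-dihydrofuran-3-yl]butanal, via Grignard reagent 3 (not isolated), via alkenylmagnesium adduct 4 (not isolated), via acetal butenolide 5 (not isolated)
Conditions: 1, Mg, THF, 50 °C; 2, i-PrMgCl (2.0 equiv), THF, 0 °C, then 3 (1.6 equiv), CuI (10 mol %), reflux; CO2, −20 °C to rt; 2 M HCl, THF, rt
Reagents that add atoms: carbon dioxide, O=C=O; water, O
Why: Anti-carbomagnesiation of a propargylic magnesium alkoxide places the alkyl group and magnesium trans, with the C–Mg bond of 4 held cis to the CH2O group on the neighbouring carbon in a five-membered chelate, and the symmetry of 2 removes any regiochemical issue. Carboxylation puts C12 cis to the C6 hydroxymethyl group, so acidification closes the butenolide 5, and the same aqueous acid hydrolyses the dioxolane to the aldehyde.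

Step 2
Reactants: 6 4-[4-(hydroxymethyl)-5-oxo-2,5-dihydrofuran-3-yl]butanal
Product: 7 4-[4-({[tert-butyl(dimethyl)silyl]oxy}methyl)-5-oxo-2,5-dihydrofuran-3-yl]butanal
Conditions: TBSCl, imidazole, DMF, 0 °C
Reagents that add atoms: tert-butyldimethylsilyl chloride, CC(C)(C)[Si](C)(C)Cl
Why: Standard silylation of the only hydroxyl group; the aldehyde and the butenolide are inert to the silyl chloride and imidazole.

Step 3
Reactants: 7 4-[4-({[tert-butyl(dimethyl)silyl]oxy}methyl)-5-oxo-2,5-dihydrofuran-3-yl]butanal
Product: 8 4-[4-({[tert-butyl(dimethyl)silyl]oxy}methyl)-5-oxo-2,5-dihydrofuran-3-yl]-2-methylidenebutanal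
Conditions: 37% aq. HCHO, pyrrolidine (10 mol %), EtCO2H (10 mol %), i-PrOH, 45 °C
Reagents that add atoms: formaldehyde, C=O
Why: Amine–carboxylic acid catalysed α-methylenation of an aldehyde (Mannich condensation followed by loss of the amine) installs C14 on C10. Only the aldehyde forms an enamine, so the butenolide CH2 groups stay untouched.

Step 4
Reactants: 9 but-3-yn-2-ol (racemic)
Product: 11 (Z)-4-iodo-3-methylbut-3-en-2-ol (racemic), via alkenylmagnesium species 10 (not isolated)
Conditions: MeMgBr (3 equiv), CuI (10 mol %), THF, −10 °C to rt; I2, −78 to 0 °C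
Reagents that add atoms: methylmagnesium bromide, C[Mg]Br; iodine, II
Why: CuI-catalysed anti-carbomagnesiation of a propargylic alkoxide delivers the methyl group to the internal alkyne carbon and leaves magnesium on the terminal carbon, cis to the carbinol carbon in the chelate 10. Iodinolysis of the C–Mg bond with retention fixes the Z geometry that becomes the ring alkene C4=C5.

Step 5
Reactants: 11 (Z)-4-iodo-3-methylbut-3-en-2-ol
Product: 12 (Z)-4-iodo-3-methylbut-3-en-2-one
Conditions: MnO2 (excess), CH2Cl2, rt, dark
Reagents that add atoms: none
Why: Heterogeneous, neutral oxidation of an allylic alcohol with MnO2 gives the enone without acid or base that could isomerise the Z iodoalkene; the ketone is used at once.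

Step 6
Reactants: 12 (Z)-4-iodo-3-methylbut-3-en-2-one; 8 4-[4-({[tert-butyl(dimethyl)silyl]oxy}methyl)-5-oxo-2,5-dihydrofuran-3-yl]-2-methylidenebutanal
Product: 15 3-({[tert-butyl(dimethyl)silyl]oxy}methyl)-4-[(4S,7Z)-4-hydroxy-8-iodo-7-methyl-3-methylidene-6-oxooct-7-en-1-yl]furan-2(5H)-one, via boron enolate 13 (not isolated), via boron aldolate 14 (not isolated)
Conditions: 12 (1.5 equiv), (+)-Ipc2BCl (1.7 equiv), Et3N (2.0 equiv), Et2O, 0 °C; 8, −78 to −20 °C; pH 7 buffer, MeOH, 30% H2O2, 0 °C
Reagents that add atoms: none
Why: Paterson aldol: 12 can enolise only at its α-methyl group, and the diisopinocampheylboron enolate 13 adds to the aldehyde through a cyclic transition state to give the aldolate 14, which the oxidative work-up cleaves. The (+)-configured ligands are expected to direct attack to the si face of the formyl group and so set C1 as S; 2-substituted acroleins are among the better acceptors for this reagent.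

Step 7
Reactants: 15 3-({[tert-butyl(dimethyl)silyl]oxy}methyl)-4-[(4S,7Z)-4-hydroxy-8-iodo-7-methyl-3-methylidene-6-oxooct-7-en-1-yl]furan-2(5H)-one
Product: 16 3-({[tert-butyl(dimethyl)silyl]oxy}methyl)-4-[(4S,6S,7Z)-4,6-dihydroxy-8-iodo-7-methyl-3-methylideneoct-7-en-1-yl]furan-2(5H)-one
Conditions: Me4NBH(OAc)3 (5 equiv), MeCN–AcOH (1:1), −30 °C
Reagents that add atoms: none
Why: Evans–Saksena reduction: the C1 hydroxyl displaces acetate on boron and hydride is delivered intramolecularly to the C3 ketone through a chair-like six-membered transition state, which gives the 1,3-anti diol and so sets C3 as S. The triacetoxyborohydride does not reduce the butenolide or attack the iodoalkene.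

Step 8
Reactants: 16 3-({[tert-butyl(dimethyl)silyl]oxy}methyl)-4-[(4S,6S,7Z)-4,6-dihydroxy-8-iodo-7-methyl-3-methylideneoct-7-en-1-yl]furan-2(5H)-one
Product: 17 (4S,6S,7Z)-1-[4-({[tert-butyl(dimethyl)silyl]oxy}methyl)-5-oxo-2,5-dihydrofuran-3-yl]-8-iodo-7-methyl-3-methylideneoct-7-ene-4,6-diyl diacetate
Conditions: Ac2O, pyridine, DMAP (cat.), CH2Cl2, 0 °C to rt
Reagents that add atoms: acetic anhydride, CC(=O)OC(C)=O
Why: DMAP-catalysed acylation of both secondary allylic alcohols; no stereocentre is touched and the silyl ether keeps C13 apart from the acetates.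

Step 9
Reactants: 17 (4S,6S,7Z)-1-[4-({[tert-butyl(dimethyl)silyl]oxy}methyl)-5-oxo-2,5-dihydrofuran-3-yl]-8-iodo-7-methyl-3-methylideneoct-7-ene-4,6-diyl diacetate
Product: 18 (4S,6S,7Z)-1-[5-{[tert-butyl(dimethyl)silyl]oxy}-4-({[tert-butyl(dimethyl)silyl]oxy}methyl)furan-3-yl]-8-iodo-7-methyl-3-methylideneoct-7-ene-4,6-diyl diacetate
Conditions: TBSOTf (1.3 equiv), Et3N (2 equiv), CH2Cl2, 0 °C; rapid filtration, used at once
Reagents that add atoms: tert-butyldimethylsilyl trifluoromethanesulfonate, CC(C)(C)[Si](C)(C)OS(=O)(=O)C(F)(F)F
Why: Soft enolisation of a butenolide: loss of a C6 proton gives the aromatic 2-silyloxyfuran, a driving force that the acetates lack, so they are not enolised by the amine and silyl triflate.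

Step 10
Reactants: 18 (4S,6S,7Z)-1-[5-{[tert-butyl(dimethyl)silyl]oxy}-4-({[tert-butyl(dimethyl)silyl]oxy}methyl)furan-3-yl]-8-iodo-7-methyl-3-methylideneoct-7-ene-4,6-diyl diacetate
Product: 20 (4S,6S,7Z)-1-[4-({[tert-butyl(dimethyl)silyl]oxy}methyl)-2-hydroxy-5-oxo-2,5-dihydrofuran-3-yl]-8-iodo-7-methyl-3-methylideneoct-7-ene-4,6-diyl diacetate (both hemiacetal epimers at C6), via silyl formyl ester 19 (not isolated)
Conditions: DMDO (1.05 equiv, acetone), CH2Cl2, −78 °C; pH 7 buffer, THF, 0 °C
Reagents that add atoms: dimethyldioxirane, CC1(C)OO1
Why: Electrophilic oxygen transfer to the electron-rich silyloxyfuran at C6 and ring opening give the silyl (Z)-4-oxo-enoate 19; at −78 °C this should be far faster than epoxidation of the 1,1-disubstituted or the iodo-substituted alkene. The labile silyl ester hydrolyses on work-up and the acid closes to the hydroxybutenolide, whose C6 epimers both serve in the next step.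

Step 11
Reactants: 20 (4S,6S,7Z)-1-[4-({[tert-butyl(dimethyl)silyl]oxy}methyl)-2-hydroxy-5-oxo-2,5-dihydrofuran-3-yl]-8-iodo-7-methyl-3-methylideneoct-7-ene-4,6-diyl diacetate
Product: 21 methyl (2Z,7S,9S,10Z)-7,9-diacetoxy-2-({[tert-butyl(dimethyl)silyl]oxy}methyl)-3-formyl-11-iodo-10-methyl-6-methylideneundeca-2,10-dienoate
Conditions: MeI (3 equiv), K2CO3 (1.5 equiv), DMF, 0 °C
Reagents that add atoms: iodomethane, CI
Why: Under carbonate the pseudo-acid opens to the formyl carboxylate, and O-alkylation of the carboxylate gives the open-chain methyl ester. The cis relation of CHO and CO2Me at C7=C11 is inherited from the ring, and the absence of an alcohol solvent protects the acetates.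

Step 12
Reactants: 21 methyl (2Z,7S,9S,10Z)-7,9-diacetoxy-2-({[tert-butyl(dimethyl)silyl]oxy}methyl)-3-formyl-11-iodo-10-methyl-6-methylideneundeca-2,10-dienoate
Product: 24 (7S,9S,10Z,11aR)-3-({[tert-butyl(dimethyl)silyl]oxy}methyl)-10-methyl-6-methylidene-2-oxo-2,4,5,6,7,8,9,11a-octahydrocyclodeca[b]furan-7,9-diyl diacetate, via alkenylchromium species 22 (not isolated), via chromium alkoxide 23 (not isolated)
Conditions: CrCl2 (8 equiv), N-[2-(4-isopropyl-4,5-dihydrooxazol-2-yl)-6-methylphenyl]methanesulfonamide (8.8 equiv, antipode giving (11aR)-24), Et3N (8.8 equiv), THF, rt; NiCl2 (0.2 equiv); 21 added over 10 h (final 2 mM), rt; aqueous work-up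
Reagents that add atoms: none
Why: Intramolecular Nozaki–Hiyama–Kishi reaction: zerovalent nickel, formed from NiCl2 and divalent chromium, inserts into the C5–I bond with retention of the Z geometry, the alkenyl group passes to chromium to give the alkenyl trivalent chromium species 22, and this adds to the C6 formyl group only, since alkenylchromium reagents do not add to esters or acetates. The closest known reactions are macrocyclisations of alkenyl iodides onto aldehydes under these metals and the spontaneous lactonisation of γ-hydroxy-(Z)-enoates. Formation of C5–C6 closes the ten-membered carbocycle in a 10-exo-trig mode and gives the alkoxide 23, whose oxygen lies cis to the C12 ester across the tetrasubstituted C7=C11 bond; acyl substitution at C12 (5-exo-trig) then closes the butenolide and expels methoxide, which makes the sequence irreversible. The new stereocentre C6 is controlled by the sulfonamide-bound chromium, which differentiates the aldehyde faces, supported by the C3 acetoxy centre next to the nucleophilic carbon and by the conformational demand of the Z alkene in the forming ring; the ligand antipode is chosen so that these effects converge on the 6R alkoxide. The step needs chemoselectivity for the aldehyde, retention of alkene geometry, face selectivity at C6 and cyclisation in preference to intermolecular coupling; these rest, in that order, on the carbonyl selectivity of organochromium reagents, the trisubstituted nature of the iodoalkene, the chiral ligand, and slow addition at high dilution. Any hydroxy ester that survives closes on work-up.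

Step 13
Reactants: 24 (7S,9S,10Z,11aR)-3-({[tert-butyl(dimethyl)silyl]oxy}methyl)-10-methyl-6-methylidene-2-oxo-2,4,5,6,7,8,9,11a-octahydrocyclodeca[b]furan-7,9-diyl diacetate
Product: 25 (7S,9S,10Z,11aR)-3-(hydroxymethyl)-10-methyl-6-methylidene-2-oxo-2,4,5,6,7,8,9,11a-octahydrocyclodeca[b]furan-7,9-diyl diacetate (in the atom labels used here: 1S, 3S, 6R)
Conditions: HF·pyridine, pyridine, THF, 0 °C to rt
Reagents that add atoms: none
Why: Fluoride-mediated cleavage of a primary silyl ether; buffering with pyridine keeps the medium mild enough that the allylic acetates and the epimerisable C6 centre should be unaffected.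

## Compound list

1 | 2-(3-chloropropyl)-1,3-dioxolane | ClCCCC1OCCO1 | starting material
2 | but-2-yne-1,4-diol | OCC#CCO | starting material
3 | [3-(1,3-dioxolan-2-yl)propyl]magnesium chloride (not isolated) | Cl[Mg]CCCC1OCCO1 | intermediate
4 | alkenylmagnesium adduct of 2 and 3, magnesium on carbon cis to the neighbouring CH2O group (not isolated) | Cl[Mg]OC/C(CCCC1OCCO1)=C(\[Mg]Cl)CO[Mg]Cl | intermediate
5 | 4-[3-(1,3-dioxolan-2-yl)propyl]-3-(hydroxymethyl)furan-2(5H)-one (not isolated) | OCC1=C(CCCC2OCCO2)COC1=O | intermediate
6 | 4-[4-(hydroxymethyl)-5-oxo-2,5-dihydrofuran-3-yl]butanal | O=CCCCC1=C(CO)C(=O)OC1 | intermediate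
7 | 4-[4-({[tert-butyl(dimethyl)silyl]oxy}methyl)-5-oxo-2,5-dihydrofuran-3-yl]butanal | O=CCCCC1=C(CO[Si](C)(C)C(C)(C)C)C(=O)OC1 | intermediate
8 | 4-[4-({[tert-butyl(dimethyl)silyl]oxy}methyl)-5-oxo-2,5-dihydrofuran-3-yl]-2-methylidenebutanal | C=C(C=O)CCC1=C(CO[Si](C)(C)C(C)(C)C)C(=O)OC1 | intermediate
9 | but-3-yn-2-ol (racemic) | CC(O)C#C | starting material
10 | bromomagnesium alkoxide of (Z)-4-(bromomagnesio)-3-methylbut-3-en-2-ol (not isolated) | CC(O[Mg]Br)/C(C)=C\[Mg]Br | intermediate
11 | (Z)-4-iodo-3-methylbut-3-en-2-ol (racemic) | CC(O)/C(C)=C\I | intermediate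
12 | (Z)-4-iodo-3-methylbut-3-en-2-one | CC(=O)/C(C)=C\I | intermediate
13 | (Z)-4-iodo-3-methylbuta-1,3-dien-2-yl diisopinocampheylborinate, (+)-Ipc series (not isolated) | C=C(OB([C@H]1C[C@H]2C[C@@H]([C@@H]1C)C2(C)C)[C@H]1C[C@H]2C[C@@H]([C@@H]1C)C2(C)C)/C(C)=C\I | intermediate
14 | diisopinocampheylboron aldolate of 15 (not isolated) | I/C=C(/C)C(=O)C[C@H](OB([C@H]1C[C@H]2C[C@@H]([C@@H]1C)C2(C)C)[C@H]1C[C@H]2C[C@@H]([C@@H]1C)C2(C)C)C(=C)CCC1=C(CO[Si](C)(C)C(C)(C)C)C(=O)OC1 | intermediate
15 | 3-({[tert-butyl(dimethyl)silyl]oxy}methyl)-4-[(4S,7Z)-4-hydroxy-8-iodo-7-methyl-3-methylidene-6-oxooct-7-en-1-yl]furan-2(5H)-one | I/C=C(/C)C(=O)C[C@H](O)C(=C)CCC1=C(CO[Si](C)(C)C(C)(C)C)C(=O)OC1 | intermediate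
16 | 3-({[tert-butyl(dimethyl)silyl]oxy}methyl)-4-[(4S,6S,7Z)-4,6-dihydroxy-8-iodo-7-methyl-3-methylideneoct-7-en-1-yl]furan-2(5H)-one | I/C=C(/C)[C@@H](O)C[C@H](O)C(=C)CCC1=C(CO[Si](C)(C)C(C)(C)C)C(=O)OC1 | intermediate
17 | (4S,6S,7Z)-1-[4-({[tert-butyl(dimethyl)silyl]oxy}methyl)-5-oxo-2,5-dihydrofuran-3-yl]-8-iodo-7-methyl-3-methylideneoct-7-ene-4,6-diyl diacetate | I/C=C(/C)[C@@H](OC(C)=O)C[C@H](OC(C)=O)C(=C)CCC1=C(CO[Si](C)(C)C(C)(C)C)C(=O)OC1 | intermediate
18 | (4S,6S,7Z)-1-[5-{[tert-butyl(dimethyl)silyl]oxy}-4-({[tert-butyl(dimethyl)silyl]oxy}methyl)furan-3-yl]-8-iodo-7-methyl-3-methylideneoct-7-ene-4,6-diyl diacetate | I/C=C(/C)[C@@H](OC(C)=O)C[C@H](OC(C)=O)C(=C)CCc1coc(O[Si](C)(C)C(C)(C)C)c1CO[Si](C)(C)C(C)(C)C | intermediate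
19 | tert-butyl(dimethyl)silyl (2Z,7S,9S,10Z)-7,9-diacetoxy-2-({[tert-butyl(dimethyl)silyl]oxy}methyl)-3-formyl-11-iodo-10-methyl-6-methylideneundeca-2,10-dienoate (not isolated) | I/C=C(/C)[C@@H](OC(C)=O)C[C@H](OC(C)=O)C(=C)CC/C(C=O)=C(\CO[Si](C)(C)C(C)(C)C)C(=O)O[Si](C)(C)C(C)(C)C | intermediate
20 | (4S,6S,7Z)-1-[4-({[tert-butyl(dimethyl)silyl]oxy}methyl)-2-hydroxy-5-oxo-2,5-dihydrofuran-3-yl]-8-iodo-7-methyl-3-methylideneoct-7-ene-4,6-diyl diacetate, both hemiacetal epimers | I/C=C(/C)[C@@H](OC(C)=O)C[C@H](OC(C)=O)C(=C)CCC1=C(CO[Si](C)(C)C(C)(C)C)C(=O)OC1O | intermediate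
21 | methyl (2Z,7S,9S,10Z)-7,9-diacetoxy-2-({[tert-butyl(dimethyl)silyl]oxy}methyl)-3-formyl-11-iodo-10-methyl-6-methylideneundeca-2,10-dienoate | I/C=C(/C)[C@@H](OC(C)=O)C[C@H](OC(C)=O)C(=C)CC/C(C=O)=C(\CO[Si](C)(C)C(C)(C)C)C(=O)OC | intermediate
22 | methyl (2Z,7S,9S,10Z)-7,9-diacetoxy-2-({[tert-butyl(dimethyl)silyl]oxy}methyl)-11-(dichlorochromio)-3-formyl-10-methyl-6-methylideneundeca-2,10-dienoate (not isolated) | Cl[Cr](Cl)/C=C(/C)[C@@H](OC(C)=O)C[C@H](OC(C)=O)C(=C)CC/C(C=O)=C(\CO[Si](C)(C)C(C)(C)C)C(=O)OC | intermediate
23 | methyl (2Z)-2-[(2R,3Z,5S,7S)-5,7-diacetoxy-2-[(dichlorochromio)oxy]-4-methyl-8-methylidenecyclodec-3-en-1-ylidene]-3-{[tert-butyl(dimethyl)silyl]oxy}propanoate (not isolated) | C=C1CC/C(=C(\CO[Si](C)(C)C(C)(C)C)C(=O)OC)[C@H](O[Cr](Cl)Cl)/C=C(/C)[C@@H](OC(C)=O)C[C@@H]1OC(C)=O | intermediate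
24 | (7S,9S,10Z,11aR)-3-({[tert-butyl(dimethyl)silyl]oxy}methyl)-10-methyl-6-methylidene-2-oxo-2,4,5,6,7,8,9,11a-octahydrocyclodeca[b]furan-7,9-diyl diacetate | C=C1CCC2=C(CO[Si](C)(C)C(C)(C)C)C(=O)O[C@@H]2/C=C(/C)[C@@H](OC(C)=O)C[C@@H]1OC(C)=O | intermediate
25 | (7S,9S,10Z,11aR)-3-(hydroxymethyl)-10-methyl-6-methylidene-2-oxo-2,4,5,6,7,8,9,11a-octahydrocyclodeca[b]furan-7,9-diyl diacetate | C=C1CCC2=C(CO)C(=O)O[C@@H]2/C=C(/C)[C@@H](OC(C)=O)C[C@@H]1OC(C)=O | target

## Step count and least certain steps

Total step count: 13. Longest linear sequence: 11 steps (steps 1–3 and 6–13); steps 4 and 5 make the second fragment.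

Step 12 (key step). The most likely failure is insufficient face selectivity at C6, because the strain of the forming ten-membered ring may override the ligand. Slow cyclisation would also let protodeiodination, intermolecular coupling, or one-electron reduction of the doubly activated C7=C11 alkene by divalent chromium compete. Which ligand antipode is matched cannot be predicted with certainty, so both would be tried. The fallback changes the control element from the addition to a later equilibration. It sets out from 21 under the conditions of step 12. The unwanted (6S)-epimer of 24, F1, is separated and converted with TBSOTf and Et3N, as in step 9, into the ring-fused 2-silyloxyfuran F2, in which C6 is planar. Protonation of F2 (aqueous HCl in THF at −20 °C, then Et3N to bring the alkene into conjugation) returns 24 together with F1, which is recycled. The route is rejoined at 24.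

Step 1. Anti-carbomagnesiation with a functionalised primary alkylmagnesium chloride may be sluggish, so that the alkyne is left unconsumed or carboxylation is incomplete. The fallback builds the same butenolide by cross-coupling and replaces 1 and 2. 3,4-Dibromofuran-2(5H)-one F3 is coupled at its more electrophilic C4 position with the borane F5, made from 4,4-diethoxybut-1-ene F4 and 9-BBN (Suzuki coupling, PdCl2(dppf), K3PO4), to give the bromo butenolide F6. Stille coupling of F6 with Bu3SnCH2OH (Pd(PPh3)4, dioxane, heat) gives the hydroxymethyl butenolide acetal F7. Aqueous acid then frees the aldehyde and the route is rejoined at 6.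

Step 6. Methyl ketone aldols with diisopinocampheylboron enolates give only moderate enantioselectivity in general, and the sense may depend on the bulk of the ketone. In addition, Et3N or chloride could add to the β-iodoenone and erode the Z geometry. Since C3 is later set from C1, any loss of enantiopurity here cannot be removed as a diastereomer. The enantiomeric purity of 15 would be checked by MTPA ester analysis. The fallback changes to a catalytic, open-transition-state aldol and sets out from 12. LiN(SiMe3)2 and Me3SiCl at −78 °C give the trimethylsilyl enol ether F8 without exposing the iodoenone to a nucleophilic amine. A Mukaiyama aldol of F8 with 8, promoted by SiCl4 under chiral bisphosphoramide Lewis-base catalysis at −78 °C, gives 15 after aqueous work-up, where the route is rejoined.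

Step 11. Alkylation may take place on the cyclic form to give the pseudo-ester, or base may isomerise the formyl acrylate. Either would remove the cis aldehyde–ester arrangement that the key step needs. The fallback avoids the esterification altogether and sets out from 17. TIPSOTf and Et3N give the triisopropylsilyloxyfuran F9, and DMDO at −78 °C gives the more robust triisopropylsilyl (Z)-formyl ester F10, isolated without hydrolysis. F10 is submitted directly to the conditions of step 12, where the silyl ester serves as the acyl donor and a silanolate leaves. The route is rejoined at 24.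

## Further compounds

F1 | step 12 | (7S,9S,10Z,11aS)-3-({[tert-butyl(dimethyl)silyl]oxy}methyl)-10-methyl-6-methylidene-2-oxo-2,4,5,6,7,8,9,11a-octahydrocyclodeca[b]furan-7,9-diyl diacetate (C6 epimer of 24) | C=C1CCC2=C(CO[Si](C)(C)C(C)(C)C)C(=O)O[C@H]2/C=C(/C)[C@@H](OC(C)=O)C[C@@H]1OC(C)=O
F2 | step 12 | (7S,9S,10Z)-2-{[tert-butyl(dimethyl)silyl]oxy}-3-({[tert-butyl(dimethyl)silyl]oxy}methyl)-10-methyl-6-methylidene-4,5,6,7,8,9-hexahydrocyclodeca[b]furan-7,9-diyl diacetate | C=C1CCc2c(CO[Si](C)(C)C(C)(C)C)c(O[Si](C)(C)C(C)(C)C)oc2/C=C(/C)[C@@H](OC(C)=O)C[C@@H]1OC(C)=O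
F3 | step 1 | 3,4-dibromofuran-2(5H)-one | O=C1OCC(Br)=C1Br
F4 | step 1 | 4,4-diethoxybut-1-ene | C=CCC(OCC)OCC
F5 | step 1 | 9-(4,4-diethoxybutyl)-9-borabicyclo[3.3.1]nonane | CCOC(CCCB1C2CCCC1CCC2)OCC
F6 | step 1 | 3-bromo-4-(4,4-diethoxybutyl)furan-2(5H)-one | CCOC(CCCC1=C(Br)C(=O)OC1)OCC
F7 | step 1 | 4-(4,4-diethoxybutyl)-3-(hydroxymethyl)furan-2(5H)-one | CCOC(CCCC1=C(CO)C(=O)OC1)OCC
F8 | step 6 | (Z)-(4-iodo-3-methylbuta-1,3-dien-2-yl)oxy(trimethyl)silane | C=C(O[Si](C)(C)C)/C(C)=C\I
F9 | step 11 | (4S,6S,7Z)-1-[4-({[tert-butyl(dimethyl)silyl]oxy}methyl)-5-{[tri(propan-2-yl)silyl]oxy}furan-3-yl]-8-iodo-7-methyl-3-methylideneoct-7-ene-4,6-diyl diacetate | I/C=C(/C)[C@@H](OC(C)=O)C[C@H](OC(C)=O)C(=C)CCc1coc(O[Si](C(C)C)(C(C)C)C(C)C)c1CO[Si](C)(C)C(C)(C)C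
F10 | step 11 | tri(propan-2-yl)silyl (2Z,7S,9S,10Z)-7,9-diacetoxy-2-({[tert-butyl(dimethyl)silyl]oxy}methyl)-3-formyl-11-iodo-10-methyl-6-methylideneundeca-2,10-dienoate | I/C=C(/C)[C@@H](OC(C)=O)C[C@H](OC(C)=O)C(=C)CC/C(C=O)=C(\CO[Si](C)(C)C(C)(C)C)C(=O)O[Si](C(C)C)(C(C)C)C(C)C
A1 | alternative 1 | cis-fused hydroazulenol mesylate with C4–C10 bond, C10 hydroxyl, C5 mesylate, C6 4-methoxybenzyl ether, C7 dioxolane and C1/C3 silyl ethers | C[C@]12[C@@H](OS(C)(=O)=O)[C@@H](OCc3ccc(OC)cc3)C3(OCCO3)CC[C@@]1(O)[C@@H](O[Si](C)(C)C(C)(C)C)C[C@@H]2O[Si](C)(C)C(C)(C)C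
A2 | alternative 1 | ten-membered C10 ketone with Z C4=C5 alkene and C7 dioxolane | O=C1CCC2(OCCO2)[C@H](OCc3ccc(OC)cc3)/C=C(/C)[C@@H](O[Si](C)(C)C(C)(C)C)C[C@@H]1O[Si](C)(C)C(C)(C)C
A3 | alternative 2 | ten-membered lactone with C7 carbonyl, ring oxygen bound to C14 and C10=C9 methylene | C=C1COC(=O)[C@H](OCc2ccc(OC)cc2)/C=C(/C)[C@@H](O[Si](C)(C)C(C)(C)C)C[C@@H]1O[Si](C)(C)C(C)(C)C
A4 | alternative 2 | ten-membered cyclic allyl vinyl ether (C8H2=C7–O–C14H2–C10=C9H2) | C=C1COC(=C)[C@H](OCc2ccc(OC)cc2)/C=C(/C)[C@@H](O[Si](C)(C)C(C)(C)C)C[C@@H]1O[Si](C)(C)C(C)(C)C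
A5 | alternative 2 | ten-membered C7 ketone with exocyclic C10=C14 methylene | C=C1CCC(=O)[C@H](OCc2ccc(OC)cc2)/C=C(/C)[C@@H](O[Si](C)(C)C(C)(C)C)C[C@@H]1O[Si](C)(C)C(C)(C)C
A6 | alternative 3 | (E)-aldoxime at C1 of the butenolide bearing the (Z)-diene side chain at C6 | C=C(/C=N/O)CCC1=C(CO[Si](C)(C)C(C)(C)C)C(=O)O[C@@H]1/C=C(/C)C=C
A7 | alternative 3 | C1 nitrile oxide of the same butenolide diene | C=C(C#[N+][O-])CCC1=C(CO[Si](C)(C)C(C)(C)C)C(=O)O[C@@H]1/C=C(/C)C=C
A8 | alternative 3 | isoxazoline-bridged ten-membered butenolide | C=C1CCC2=C(CO[Si](C)(C)C(C)(C)C)C(=O)O[C@@H]2/C=C(/C)[C@@H]3CC1=NO3
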